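**Numbering used throughout:** 1–7 building blocks, 8–14 flavonol assembly, 15 key-step precursor, 16 and 17 transient quinone and quinone methide, 18 key-step product, 19 Broussonol A. Prenyl = 3-methylbut-2-en-1-yl; MOM = methoxymethyl; SEM = 2-(trimethylsilyl)ethoxymethyl.

## The problem

Broussonol A (19) is a flavonol: a benzopyranone (rings A and C) carries ring B at C2, and ring B is fused across C4'–C5' to a 2,2-dimethyl-2H-pyran (ring D), so that O4' is the pyran oxygen and C5' bears the vinylic carbon. Ring A holds a 1,1-dimethylallyl group whose quaternary carbon is bonded to C8, between the C7 hydroxyl and the ring-C oxygen, and ring B keeps a free hydroxyl at C3' beside the pyran oxygen. The molecule has no stereocentre, so nothing has to be controlled in space. Every difficulty is constitutional: which ortho carbon of O7 receives the tertiary carbon, which ring-B carbon is oxygenated, and through which oxygen ring D closes. The fragile parts are the ortho-(1,1-dimethylallyl)phenol, which cyclises to a dihydrofuran under strong acid or long heating, and the vinyl and chromene double bonds, which exclude hydrogenolysis and electrophilic oxidants late in the route. Ring A and the 3-hydroxypyranone are themselves oxidisable. Four hydroxyls must be told apart, because the oxidant of the key event may meet only one free phenol. The enabling feature is that the array C3'–OH / C4'–O–C(CH3)2–CH=CH–C5' is a constitutional isomer of a 5'-prenyl-3',4'-ortho-quinone. The prenyl CH2 is linked through C5'=C6' and C1'=C2' to the C3' carbonyl, so loss of one proton there gives the 1-oxatriene O=C4'–C5'=CH–CH=C(CH3)2, which can close to ring D. Both the C3' oxygen and ring D can therefore be drawn from a plain 4'-hydroxy-5'-prenyl ring B.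

## Retrosynthesis

**Deprotection.** The last bonds cut are the three acetal C–O bonds at O3, O5 and O7, which takes 19 back to its tris-MOM ether 18. Acetals are preferred to benzyl or methyl ethers because their removal needs neither hydrogen nor a strong Lewis acid, which the vinyl group, the chromene and the ortho-(tert-prenyl)phenol would not tolerate. The forward step only has to be mild enough not to protonate the two alkenes.

**Ring D and the C3' oxygen (key disconnection).** In 18 the O4'–C(CH3)2 bond and the C3'–O bond are cut together. Retro-electrocyclic opening of the pyran gives the vinyl ortho-quinone methide 17, its tautomer is the 5'-prenyl-3',4'-quinone 16, and removal of the C3' oxygen leads to the 4'-hydroxy-5'-prenyl flavone 15. The neighbouring cut, which would bring in a preformed 8-hydroxychromene, requires regiocontrol on a catechol and a fourth protecting group. This cut needs neither, and its ring B comes from a para-substituted phenol by one C-alkylation. Precursor 15 is simpler by one ring and one oxygen. The forward reaction must oxygenate C3' only, and the quinone must tautomerise faster than it is reduced or trapped.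

**Unveiling the lone phenol.** 15 comes from 14 by cleaving the 4'-O acetal, and 14 from diol 13 by cutting the O3 and O7 MOM groups. The ring-B oxygen thus needs a group that survives hydroxide, peroxide, 190 °C and hydride and then falls to a reagent that ignores MOM ethers. A SEM ether cleaved by fluoride meets this; an aryl silyl ether para to a carbonyl would be lost in the hydroxide steps. Protecting O3 and O7 in one operation after the sigmatropic step saves a step over doing them separately.

**The tertiary carbon on C8.** Cutting C8–C(CH3)2 in 13 and rejoining the allyl terminus to O7 gives the 7-O-prenyl flavonol 11, by way of dienone 12. A [3,3] shift is the direct way to form an aryl–quaternary carbon bond with allyl inversion; electrophilic prenylation would give the linear isomer and would not choose between C6 and C8. The precursor loses its only carbon substituent on ring A. The forward reaction has to prefer C8 over C6 and stop before the new phenol adds to its own vinyl group.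

**Ring C.** The O1–C2 and C3–O bonds of 11 are cut back to the 2'-hydroxychalcone 9 (through dihydroflavonol 10). The Cα=Cβ bond of 9 is then cut to acetophenone 7 and aldehyde 4 (through aldol 8). This divides the skeleton into two pieces of similar size joined by a condensation that needs no activation. Acyl-transfer routes to the flavonol would need an α-oxygenated ketone. The forward oxidative cyclisation must close six-membered (flavonol) rather than five-membered (aurone).

**Building blocks.** Aldehyde 4 is the SEM ether of 3, which is the ortho C-prenylation product of 4-hydroxybenzaldehyde 1 with prenyl bromide 2. Acetophenone 7 is the mono-MOM ether of 6, the 4-O-prenyl ether of 2,4,6-trihydroxyacetophenone 5 with the same bromide 2. The symmetry of 6 makes the choice of which chelated hydroxyl to cap irrelevant.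

## Roads not taken

**Alternative 1:** Ring A would be built rather than bought. A 3-alkoxycyclobutenone A2 and a siloxyalkyne A3 that already carries the 1,1-dimethylallyl group would be heated together. Ring opening to a vinylketene, [2+2] addition to the alkyne, four-electron opening and six-electron closure would give the resorcinol derivative A1, forming C8–C8a and C6–C7.
- Merit: the tertiary group sits at C8 by construction, with three differentiated oxygens and no C6/C8 question. In this respect it is better than the Claisen step of the chosen plan, which can only offer bond fixation in the chromone as its argument, and relocation of the shift as a reserve.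
- Weak points: A3 has a quaternary propargylic carbon and needs its own multistep preparation. A1 is still only ring A; acylation, chalcone formation, ring C closure and the whole ring B/D problem remain. The ethyl ether at O5 in A1 must later be cleaved with a Lewis acid in the presence of the chromene and the tert-prenyl phenol.
- Comparison: the key step would be spent on the one ring that is commercially available with all three oxygens in place. The route would be several steps longer, whereas the chosen plan spends its key step on the part that is hard, namely ring D with its adjacent free hydroxyl.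

**Alternative 2:** Ring C would be closed at O1–C8a. The enolate of a 2-alkoxy-1,3-diketone A5, bearing a 2,4,6-trifluorophenyl ketone, displaces an ortho fluoride under carbonate base to give the 5,7-difluoroflavonol ether A4.
- Merit: the closure can only give the six-membered ring, so it has no aurone problem. It also joins ring B/D late and convergently. In these respects it is better than steps 5 and 6 of the chosen plan, whose peroxide cyclisation must be steered between two ring sizes.
- Weak points: both remaining fluorides of A4 must be exchanged for oxygen by two further aromatic substitutions. The C8 tertiary group still needs an O-prenyl ether and a sigmatropic shift on a now fully dressed chromene. The ring B/D acid must be made separately from a catechol, with regiocontrol of the pyran fusion and an extra protecting group on O3'.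
- Comparison: the chosen plan accepts a less certain ring-C closure, but needs no fluorine–oxygen exchange and obtains ring D and the C3' oxygen from one prenyl group in one flask.

**Alternative 3:** Ring B would be made last. The pyrano-fused 2-pyranone A8 adds as a diene to the terminal alkyne of the 2-ethynylchromone A7, forming C5'–C6' and C1'–C2', and decarboxylative aromatisation of the bridged lactone gives tetra-O-MOM Broussonol A, A6.
- Merit: on paper this is the most convergent plan. Every substituent of ring B is carried in by A8, and A6 is one deprotection from the target, so the end-game is shorter than in the chosen plan.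
- Weak points: A8 needs a 4,5-dioxygenated 2-pyranone without a C6 substituent, which is not a simple compound. A7 requires a complete ring A/C system with a C2 alkyne. The regiochemistry of the cycloaddition is not fixed, because the two donor oxygens of A8 polarise the diene in opposite senses. The temperatures usual for pyranone cycloadditions put the vinyl group of A7 and the chromene double bond at risk as competing dienophiles or in retro-electrocyclic opening.
- Comparison: the chosen plan is linear after the condensation and has one untested step. Against that it sets commercial building blocks, known reaction types for every other step, and a ring-D closure whose regiochemistry is dictated by the substrate.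

Key step: step 10

Assumption: the 4'-oxygen is carried as its SEM ether because an aryl silyl ether would not survive the hydroxide of steps 5 and 6; compounds 8, 10 and 12 are racemic and lose their stereocentres within the step that forms them.

## Route

Step 1
Reactants: 1 4-hydroxybenzaldehyde; 2 prenyl bromide (1-bromo-3-methylbut-2-ene)
Product: 3 4-hydroxy-3-(3-methylbut-2-en-1-yl)benzaldehyde
Conditions: KOH (10% aq), rt, 24 h; then dilute HCl
Reagents that add atoms: none
Why: Direct ortho C-alkylation of an ambident phenoxide in water, where hydrogen bonding shields oxygen and the para position is blocked by the formyl group; the O-prenyl ether and the 3,5-diprenyl compound are separable by-products of this known transformation.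

Step 2
Reactants: 3 4-hydroxy-3-(3-methylbut-2-en-1-yl)benzaldehyde
Product: 4 3-(3-methylbut-2-en-1-yl)-4-{[2-(trimethylsilyl)ethoxy]methoxy}benzaldehyde
Conditions: SEMCl, i-Pr2NEt, CH2Cl2, 0 °C to rt
Reagents that add atoms: 2-(trimethylsilyl)ethoxymethyl chloride, C[Si](C)(C)CCOCCl
Why: Williamson-type acetalisation of the phenol; the SEM ether withstands hydroxide, peroxide, 190 °C and NaH and is later removed by fluoride without touching MOM ethers.

Step 3
Reactants: 5 2,4,6-trihydroxyacetophenone; 2 prenyl bromide
Product: 6 1-[2,6-dihydroxy-4-(3-methylbut-2-en-1-yloxy)phenyl]ethanone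
Conditions: K2CO3 (1.1 equiv), acetone, reflux
Reagents that add atoms: none
Why: Williamson etherification; the 4-hydroxyl is the most acidic and the only one not hydrogen-bonded to the acetyl group, so one equivalent of base and halide should alkylate it selectively on oxygen.

Step 4
Reactants: 6 1-[2,6-dihydroxy-4-(3-methylbut-2-en-1-yloxy)phenyl]ethanone
Product: 7 1-[2-hydroxy-6-(methoxymethoxy)-4-(3-methylbut-2-en-1-yloxy)phenyl]ethanone
Conditions: MOMCl (1.1 equiv), i-Pr2NEt, CH2Cl2, 0 °C
Reagents that add atoms: chloromethyl methyl ether, COCCl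
Why: Acetal formation at one of two equivalent hydroxyls; once the first is capped the other is locked in a hydrogen bond to the carbonyl and is not alkylated under amine base, so the reaction should stop at the mono ether.

Step 5
Reactants: 7 1-[2-hydroxy-6-(methoxymethoxy)-4-(3-methylbut-2-en-1-yloxy)phenyl]ethanone; 4 3-(3-methylbut-2-en-1-yl)-4-{[2-(trimethylsilyl)ethoxy]methoxy}benzaldehyde
Product: 9 (E)-1-[2-hydroxy-6-(methoxymethoxy)-4-(prenyloxy)phenyl]-3-[3-prenyl-4-(SEM-oxy)phenyl]prop-2-en-1-one, via aldol adduct 8 (not isolated)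
Conditions: KOH, EtOH/H2O, 0 °C to rt, 36 h
Reagents that add atoms: none
Why: Claisen–Schmidt condensation: the methyl ketone enolate adds to the non-enolisable aldehyde and aldol 8 loses water by E1cB to the conjugated (E)-enone; the acetals and the allyl ether are inert to hydroxide.

Step 6
Reactants: 9 (E)-1-[2-hydroxy-6-(methoxymethoxy)-4-(prenyloxy)phenyl]-3-[3-prenyl-4-(SEM-oxy)phenyl]prop-2-en-1-one
Product: 11 3-hydroxy-5-(methoxymethoxy)-7-(prenyloxy)-2-[3-prenyl-4-(SEM-oxy)phenyl]-4H-chromen-4-one, via trans-dihydroflavonol 10 (not isolated)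
Conditions: H2O2 (30% aq), NaOH (aq), MeOH, 0 °C to rt
Reagents that add atoms: hydrogen peroxide, OO
Why: Algar–Flynn–Oyamada reaction: the 2'-phenoxide closes on the β-carbon (6-endo oxa-Michael), the enolate is hydroxylated by peroxide to trans-dihydroflavonol 10, and alkaline peroxide dehydrogenates 10 to the flavonol, erasing both stereocentres; nucleophilic peroxide does not epoxidise the isolated prenyl double bonds.

Step 7
Reactants: 11 3-hydroxy-5-(methoxymethoxy)-7-(prenyloxy)-2-[3-prenyl-4-(SEM-oxy)phenyl]-4H-chromen-4-one
Product: 13 3,7-dihydroxy-5-(methoxymethoxy)-8-(2-methylbut-3-en-2-yl)-2-[3-prenyl-4-(SEM-oxy)phenyl]-4H-chromen-4-one, via C8 dienone 12 (not isolated)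
Conditions: N,N-diethylaniline (degassed), 190 °C, sealed tube, argon, 2–3 h
Reagents that add atoms: none
Why: Aromatic Claisen rearrangement: the [3,3] shift of the 7-O-prenyl ether delivers the dimethyl-bearing carbon to C8 (dienone 12), which enolises to the phenol; C8 should be preferred to C6 because the C7–C8 bond of a chromone has the higher double-bond character, as with 7-allyloxy flavones and coumarins, and the para carbon C4a is a ring-fusion atom, so no Cope shift can follow.

Step 8
Reactants: 13 3,7-dihydroxy-5-(methoxymethoxy)-8-(2-methylbut-3-en-2-yl)-2-[3-prenyl-4-(SEM-oxy)phenyl]-4H-chromen-4-one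
Product: 14 3,5,7-tris(methoxymethoxy)-8-(2-methylbut-3-en-2-yl)-2-[3-prenyl-4-(SEM-oxy)phenyl]-4H-chromen-4-one
Conditions: NaH (2.5 equiv), MOMCl (2.5 equiv), DMF, 0 °C to rt
Reagents that add atoms: chloromethyl methyl ether, COCCl
Why: Double Williamson acetalisation of the 3-enol and the hindered 7-phenol as their sodium salts; the small chloromethyl ether should still reach the oxygen flanked by the tertiary group.

Step 9
Reactants: 14 3,5,7-tris(methoxymethoxy)-8-(2-methylbut-3-en-2-yl)-2-[3-prenyl-4-(SEM-oxy)phenyl]-4H-chromen-4-one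
Product: 15 2-[4-hydroxy-3-(3-methylbut-2-en-1-yl)phenyl]-3,5,7-tris(methoxymethoxy)-8-(2-methylbut-3-en-2-yl)-4H-chromen-4-one
Conditions: Bu4NF (3 equiv), THF/DMPU, 70 °C; then H2O
Reagents that add atoms: none
Why: Fluoride attacks silicon and the 2-silylethyl group fragments (ethene, then formaldehyde from the hemiformal) to release the 4'-phenoxide; MOM ethers, the allyl groups and the pyranone are inert to fluoride, so only the ring-B phenol should be unveiled.

Step 10
Reactants: 15 2-[4-hydroxy-3-(3-methylbut-2-en-1-yl)phenyl]-3,5,7-tris(methoxymethoxy)-8-(2-methylbut-3-en-2-yl)-4H-chromen-4-one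
Product: 18 2-(8-hydroxy-2,2-dimethyl-2H-chromen-6-yl)-3,5,7-tris(methoxymethoxy)-8-(2-methylbut-3-en-2-yl)-4H-chromen-4-one, via ortho-quinone 16 (not isolated), via vinyl ortho-quinone methide 17 (not isolated)
Conditions: IBX (1.05 equiv), DMF, 0 °C to rt, dark; then Et3N (3 equiv), rt
Reagents that add atoms: 2-iodoxybenzoic acid, O=C1OI(O)(=O)c2ccccc12
Why: Proposed new method: the free 4'-phenol of 15 exchanges onto the pentavalent iodine of IBX and an oxo ligand is delivered intramolecularly to C3', the only unsubstituted ortho carbon, giving ortho-quinone 16 and 2-iodobenzoic acid (C3'–O bond). Et3N then removes a prenyl CH2 proton, which is acidified through C5'=C6'–C1'=C2'–C3'=O, so that the C3' carbonyl becomes the hydroxyl and the (Z)-vinyl ortho-quinone methide 17 appears. 17 is a 1-oxatriene (O=C4'–C5'=CH–CH=CMe2) that should close thermally by a disrotatory oxa-6π electrocyclisation, forming O4'–C(CH3)2 and the six-membered ring D with rearomatisation of ring B as the driving force, so no reductant is needed after the oxidation. The closest known reactions are the IBX ortho-oxygenation of 4'-hydroxyflavonoids to their 3',4'-quinones and the amine-catalysed isomerisation of prenyl-para-quinones to chromenols; what is untested is the amine-induced tautomerisation of a 3-prenyl-ortho-quinone in the same flask. No stereocentre is formed. The step needs oxygenation at C3' only and closure through O4' only; the first is secured because C5' carries the prenyl group and every other hydroxyl is an acetal, the second because only the C4' carbonyl is conjugated with the new diene. The 1,1-dimethylallyl group has no hydrogen on its ring-bound carbon and cannot tautomerise, and the oxidant is consumed before the amine releases the product phenol, so 18 should not be oxidised further.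

Step 11
Reactants: 18 2-(8-hydroxy-2,2-dimethyl-2H-chromen-6-yl)-3,5,7-tris(methoxymethoxy)-8-(2-methylbut-3-en-2-yl)-4H-chromen-4-one
Product: 19 Broussonol A
Conditions: HCl (1.25 M in MeOH), 40 °C
Reagents that add atoms: none
Why: Acid-catalysed transacetalisation of the three MOM ethers to dimethoxymethane; in dilute methanolic acid at 40 °C the monosubstituted vinyl group and the chromene should not be protonated fast enough to cyclise or add methanol, as in deprotections of other pyranoflavonoids.

## Compound list

1 | 4-hydroxybenzaldehyde | O=Cc1ccc(O)cc1 | starting material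
2 | prenyl bromide (1-bromo-3-methylbut-2-ene) | CC(C)=CCBr | starting material
3 | 4-hydroxy-3-(3-methylbut-2-en-1-yl)benzaldehyde | O=Cc1ccc(O)c(CC=C(C)C)c1 | intermediate
4 | 3-(3-methylbut-2-en-1-yl)-4-{[2-(trimethylsilyl)ethoxy]methoxy}benzaldehyde | O=Cc1ccc(OCOCC[Si](C)(C)C)c(CC=C(C)C)c1 | intermediate
5 | 2,4,6-trihydroxyacetophenone | CC(=O)c1c(O)cc(O)cc1O | starting material
6 | 1-[2,6-dihydroxy-4-(3-methylbut-2-en-1-yloxy)phenyl]ethanone | CC(=O)c1c(O)cc(OCC=C(C)C)cc1O | intermediate
7 | 1-[2-hydroxy-6-(methoxymethoxy)-4-(3-methylbut-2-en-1-yloxy)phenyl]ethanone | CC(=O)c1c(O)cc(OCC=C(C)C)cc1OCOC | intermediate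
8 | 3-hydroxy-1-[2-hydroxy-6-(methoxymethoxy)-4-(prenyloxy)phenyl]-3-[3-prenyl-4-(SEM-oxy)phenyl]propan-1-one, racemic | COCOc1cc(OCC=C(C)C)cc(O)c1C(=O)CC(O)c1ccc(OCOCC[Si](C)(C)C)c(CC=C(C)C)c1 | intermediate (not isolated)
9 | (E)-1-[2-hydroxy-6-(methoxymethoxy)-4-(prenyloxy)phenyl]-3-[3-prenyl-4-(SEM-oxy)phenyl]prop-2-en-1-one | COCOc1cc(OCC=C(C)C)cc(O)c1C(=O)/C=C/c1ccc(OCOCC[Si](C)(C)C)c(CC=C(C)C)c1 | intermediate
10 | trans-3-hydroxy-5-(methoxymethoxy)-7-(prenyloxy)-2-[3-prenyl-4-(SEM-oxy)phenyl]chroman-4-one, racemic, (2R,3R) enantiomer drawn | CC(C)=CCc1cc(ccc1OCOCC[Si](C)(C)C)[C@@H]1[C@@H](O)C(=O)c2c(OCOC)cc(OCC=C(C)C)cc2O1 | intermediate (not isolated)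
11 | 3-hydroxy-5-(methoxymethoxy)-7-(prenyloxy)-2-[3-prenyl-4-(SEM-oxy)phenyl]-4H-chromen-4-one | COCOc1cc(OCC=C(C)C)cc2oc(-c3ccc(OCOCC[Si](C)(C)C)c(CC=C(C)C)c3)c(O)c(=O)c12 | intermediate
12 | 3-hydroxy-5-(methoxymethoxy)-8-(2-methylbut-3-en-2-yl)-2-[3-prenyl-4-(SEM-oxy)phenyl]-8H-chromene-4,7-dione, racemic | COCOC1=CC(=O)C(C(C)(C)C=C)C2=C1C(=O)C(O)=C(c1ccc(OCOCC[Si](C)(C)C)c(CC=C(C)C)c1)O2 | intermediate (not isolated)
13 | 3,7-dihydroxy-5-(methoxymethoxy)-8-(2-methylbut-3-en-2-yl)-2-[3-prenyl-4-(SEM-oxy)phenyl]-4H-chromen-4-one | C=CC(C)(C)c1c(O)cc(OCOC)c2c(=O)c(O)c(-c3ccc(OCOCC[Si](C)(C)C)c(CC=C(C)C)c3)oc12 | intermediate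
14 | 3,5,7-tris(methoxymethoxy)-8-(2-methylbut-3-en-2-yl)-2-[3-prenyl-4-(SEM-oxy)phenyl]-4H-chromen-4-one | C=CC(C)(C)c1c(OCOC)cc(OCOC)c2c(=O)c(OCOC)c(-c3ccc(OCOCC[Si](C)(C)C)c(CC=C(C)C)c3)oc12 | intermediate
15 | 2-[4-hydroxy-3-(3-methylbut-2-en-1-yl)phenyl]-3,5,7-tris(methoxymethoxy)-8-(2-methylbut-3-en-2-yl)-4H-chromen-4-one | C=CC(C)(C)c1c(OCOC)cc(OCOC)c2c(=O)c(OCOC)c(-c3ccc(O)c(CC=C(C)C)c3)oc12 | intermediate
16 | 3-(3-methylbut-2-en-1-yl)-5-[3,5,7-tris(methoxymethoxy)-8-(2-methylbut-3-en-2-yl)-4-oxo-4H-chromen-2-yl]cyclohexa-3,5-diene-1,2-dione | C=CC(C)(C)c1c(OCOC)cc(OCOC)c2c(=O)c(OCOC)c(C3=CC(=O)C(=O)C(CC=C(C)C)=C3)oc12 | intermediate (not isolated)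
17 | (6Z)-2-hydroxy-6-(3-methylbut-2-en-1-ylidene)-4-[3,5,7-tris(methoxymethoxy)-8-(2-methylbut-3-en-2-yl)-4-oxo-4H-chromen-2-yl]cyclohexa-2,4-dien-1-one | C=CC(C)(C)c1c(OCOC)cc(OCOC)c2c(=O)c(OCOC)c(C3=C/C(=C/C=C(C)C)C(=O)C(O)=C3)oc12 | intermediate (not isolated)
18 | 2-(8-hydroxy-2,2-dimethyl-2H-chromen-6-yl)-3,5,7-tris(methoxymethoxy)-8-(2-methylbut-3-en-2-yl)-4H-chromen-4-one | C=CC(C)(C)c1c(OCOC)cc(OCOC)c2c(=O)c(OCOC)c(-c3cc(O)c4c(c3)C=CC(C)(C)O4)oc12 | intermediate
19 | Broussonol A, 3,5,7-trihydroxy-2-(8-hydroxy-2,2-dimethyl-2H-chromen-6-yl)-8-(2-methylbut-3-en-2-yl)-4H-chromen-4-one | C=CC(C)(C)c1c(O)cc(O)c2c(=O)c(O)c(-c3cc(O)c4c(c3)C=CC(C)(C)O4)oc12 | target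

## Step count and risk

Total step count: 11. Longest linear sequence: 9 steps (steps 1, 2, 5–11, or equally steps 3, 4, 5–11).

**Step 10 (key step; carries the label).** The most likely failure is that the ortho-quinone is consumed before it tautomerises. It could be reduced by electron transfer from the amine, or attacked at C2' or C6' by water or by the amine, or it could dimerise as a heterodiene. A slight excess of oxidant could also attack the amine. The fallback uses only known reactions.
- From 15, oxidation with IBX as above but quenched with aqueous Na2S2O4 is the established way from 4'-hydroxyflavonoids to their catechols. It should give 2-[3,4-dihydroxy-5-(3-methylbut-2-en-1-yl)phenyl]-3,5,7-tris(methoxymethoxy)-8-(2-methylbut-3-en-2-yl)-4H-chromen-4-one F1.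
- PhSeCl in CH2Cl2 at −78 °C then closes the only hydroxyl ortho to the prenyl group onto the tertiary carbon of the seleniranium ion (selenoetherification of an ortho-prenylphenol). This gives racemic 2-[8-hydroxy-2,2-dimethyl-3-(phenylselanyl)-3,4-dihydro-2H-chromen-6-yl]-3,5,7-tris(methoxymethoxy)-8-(2-methylbut-3-en-2-yl)-4H-chromen-4-one F2.
- Oxidation with H2O2/pyridine at 0 °C and syn elimination of the selenoxide toward the benzylic CH2, the only β-hydrogens available, returns to the route at 18.

**Step 7.** The shift may go partly to C6. On long heating the new phenol may add to its own vinyl group to give a dihydrofuran, or the ether may lose isoprene. The fallback moves the rearrangement to the acetophenone, where chelation of the 2-hydroxyl fixes the double bond toward C3.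
- From 7, heating in N,N-diethylaniline should give 1-[2,4-dihydroxy-6-(methoxymethoxy)-3-(2-methylbut-3-en-2-yl)phenyl]ethanone F3.
- MOMCl/i-Pr2NEt caps the non-chelated 4-hydroxyl to give 1-[2-hydroxy-4,6-bis(methoxymethoxy)-3-(2-methylbut-3-en-2-yl)phenyl]ethanone F4.
- Condensation with 4 under the conditions of step 5 gives (E)-1-[2-hydroxy-4,6-bis(methoxymethoxy)-3-(2-methylbut-3-en-2-yl)phenyl]-3-[3-prenyl-4-(SEM-oxy)phenyl]prop-2-en-1-one F5.
- Alkaline peroxide as in step 6 gives 3-hydroxy-5,7-bis(methoxymethoxy)-8-(2-methylbut-3-en-2-yl)-2-[3-prenyl-4-(SEM-oxy)phenyl]-4H-chromen-4-one F6.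
- MOMCl/NaH on the 3-hydroxyl returns to the route at 14.

**Step 6.** The 6'-alkoxy group twists the chalcone carbonyl out of plane. This can divert the cyclisation through the epoxide to five-membered closure and hence to an aurone. The fallback separates ring closure from C3 oxygenation.
- From 9, NaOAc in refluxing EtOH should give racemic 5-(methoxymethoxy)-7-(prenyloxy)-2-[3-prenyl-4-(SEM-oxy)phenyl]chroman-4-one F7 by oxa-Michael closure.
- I2 in pyridine at 90 °C dehydrogenates it to 5-(methoxymethoxy)-7-(prenyloxy)-2-[3-prenyl-4-(SEM-oxy)phenyl]-4H-chromen-4-one F8.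
- C3 lithiation with LiN(i-Pr)2 at −78 °C, trapping with B(OMe)3 and oxidation of the borate with H2O2/aq NaHCO3 returns to the route at 11.

**Step 1.** Competing O-alkylation and a second C-alkylation lower the return of the mono-C-prenyl phenol, and the bromide hydrolyses in the aqueous base. The fallback installs the prenyl group by cross-coupling.
- From 1, bromination (Br2, AcOH) gives 3-bromo-4-hydroxybenzaldehyde F9.
- SEMCl/i-Pr2NEt gives 3-bromo-4-{[2-(trimethylsilyl)ethoxy]methoxy}benzaldehyde F10.
- Stille coupling with tributyl(3-methylbut-2-en-1-yl)stannane and Pd(PPh3)4 (zerovalent palladium) in DMF at 100 °C returns to the route at 4.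

## Further compounds

F1 | step 10 | 2-[3,4-dihydroxy-5-(3-methylbut-2-en-1-yl)phenyl]-3,5,7-tris(methoxymethoxy)-8-(2-methylbut-3-en-2-yl)-4H-chromen-4-one | C=CC(C)(C)c1c(OCOC)cc(OCOC)c2c(=O)c(OCOC)c(-c3cc(O)c(O)c(CC=C(C)C)c3)oc12
F2 | step 10 | 2-[8-hydroxy-2,2-dimethyl-3-(phenylselanyl)-3,4-dihydro-2H-chromen-6-yl]-3,5,7-tris(methoxymethoxy)-8-(2-methylbut-3-en-2-yl)-4H-chromen-4-one, racemic | C=CC(C)(C)c1c(OCOC)cc(OCOC)c2c(=O)c(OCOC)c(-c3cc(O)c4c(c3)CC([Se]c3ccccc3)C(C)(C)O4)oc12
F3 | step 7 | 1-[2,4-dihydroxy-6-(methoxymethoxy)-3-(2-methylbut-3-en-2-yl)phenyl]ethanone | CC(=O)c1c(O)c(C(C)(C)C=C)c(O)cc1OCOC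
F4 | step 7 | 1-[2-hydroxy-4,6-bis(methoxymethoxy)-3-(2-methylbut-3-en-2-yl)phenyl]ethanone | CC(=O)c1c(O)c(C(C)(C)C=C)c(OCOC)cc1OCOC
F5 | step 7 | (E)-1-[2-hydroxy-4,6-bis(methoxymethoxy)-3-(2-methylbut-3-en-2-yl)phenyl]-3-[3-prenyl-4-(SEM-oxy)phenyl]prop-2-en-1-one | COCOc1cc(OCOC)c(C(C)(C)C=C)c(O)c1C(=O)/C=C/c1ccc(OCOCC[Si](C)(C)C)c(CC=C(C)C)c1
F6 | step 7 | 3-hydroxy-5,7-bis(methoxymethoxy)-8-(2-methylbut-3-en-2-yl)-2-[3-prenyl-4-(SEM-oxy)phenyl]-4H-chromen-4-one | C=CC(C)(C)c1c(OCOC)cc(OCOC)c2c(=O)c(O)c(-c3ccc(OCOCC[Si](C)(C)C)c(CC=C(C)C)c3)oc12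
F7 | step 6 | 5-(methoxymethoxy)-7-(prenyloxy)-2-[3-prenyl-4-(SEM-oxy)phenyl]chroman-4-one, racemic | COCOc1cc(OCC=C(C)C)cc2c1C(=O)CC(c1ccc(OCOCC[Si](C)(C)C)c(CC=C(C)C)c1)O2
F8 | step 6 | 5-(methoxymethoxy)-7-(prenyloxy)-2-[3-prenyl-4-(SEM-oxy)phenyl]-4H-chromen-4-one | COCOc1cc(OCC=C(C)C)cc2oc(-c3ccc(OCOCC[Si](C)(C)C)c(CC=C(C)C)c3)cc(=O)c12
F9 | step 1 | 3-bromo-4-hydroxybenzaldehyde | O=Cc1ccc(O)c(Br)c1
F10 | step 1 | 3-bromo-4-{[2-(trimethylsilyl)ethoxy]methoxy}benzaldehyde | O=Cc1ccc(OCOCC[Si](C)(C)C)c(Br)c1
A1 | alternative 1 | 5-ethoxy-2-(2-methylbut-3-en-2-yl)-3-(triisopropylsilyloxy)phenol | C=CC(C)(C)c1c(O)cc(OCC)cc1O[Si](C(C)C)(C(C)C)C(C)C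
A2 | alternative 1 | 3-ethoxycyclobut-2-en-1-one | CCOC1=CC(=O)C1
A3 | alternative 1 | [(3,3-dimethylpent-4-en-1-yn-1-yl)oxy]triisopropylsilane | C=CC(C)(C)C#CO[Si](C(C)C)(C(C)C)C(C)C
A4 | alternative 2 | 5,7-difluoro-3-(methoxymethoxy)-2-[8-(methoxymethoxy)-2,2-dimethyl-2H-chromen-6-yl]-4H-chromen-4-one | Fc1cc(F)c2c(=O)c(OCOC)c(-c3cc(OCOC)c4c(c3)C=CC(C)(C)O4)oc2c1
A5 | alternative 2 | 2-(methoxymethoxy)-1-[8-(methoxymethoxy)-2,2-dimethyl-2H-chromen-6-yl]-3-(2,4,6-trifluorophenyl)propane-1,3-dione | COCOC(C(=O)c1c(F)cc(F)cc1F)C(=O)c1cc(OCOC)c2c(c1)C=CC(C)(C)O2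
A6 | alternative 3 | 3,5,7-tris(methoxymethoxy)-2-[8-(methoxymethoxy)-2,2-dimethyl-2H-chromen-6-yl]-8-(2-methylbut-3-en-2-yl)-4H-chromen-4-one | C=CC(C)(C)c1c(OCOC)cc(OCOC)c2c(=O)c(OCOC)c(-c3cc(OCOC)c4c(c3)C=CC(C)(C)O4)oc12
A7 | alternative 3 | 2-ethynyl-3,5,7-tris(methoxymethoxy)-8-(2-methylbut-3-en-2-yl)-4H-chromen-4-one | C#Cc1oc2c(C(C)(C)C=C)c(OCOC)cc(OCOC)c2c(=O)c1OCOC
A8 | alternative 3 | 8-(methoxymethoxy)-2,2-dimethyl-2H,5H-pyrano[4,3-b]pyran-5-one | O=C1OC=C(OCOC)C2=C1C=CC(C)(C)O2
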